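6 questions hang here on one quantity: how much target meets starting material before the starting material is used up.

| setting | cedar | oak | autumn | summer | noon |
|---|---|---|---|---|---|
| starting material | 0.80 M | 1.6 M | 0.80 M | 0.80 M | 0.80 M |
| reagent | 2.4 M | 1.6 M | 1.60 M | 1.60 M | 1.60 M |
| free catalyst | 4 mM | 4 mM | 36 mM | 4.0 mM | 12 mM |
| remark | run made earlier | run made earlier |  |  |  |
| time |  |  | 1.5 h | 1.5 h | 1.5 h |

- cedar (time / min: target / %): 3.00: 13.0; 6.00: 24.2; 10.0: 35.1; 12.0: 42.0; 15.0: 48.7; 20.0: 60.4
- oak (time / min: target / %): 1.33: 2.5; 2.50: 4.7; 4.00: 7.4; 6.00: 12.3; 10.0: 17.5; 20.0: 25.3

(standard deviation of a reading: 1 percentage point)

* which of the two there is more of at the end, counted by the starting material in each, autumn (side product / target)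
* which of the two there is more of at the end, counted by the starting material in each, summer (side product / target)
* which of the two there is more of at the end, counted by the starting material in each, noon (side product / target)
* target at the end, in percent of the starting material charged, autumn
* target at the end, in percent of the starting material charged, summer
* target at the end, in percent of the starting material charged, noon

- a species is counted by the starting material in it: one side product counts as two
- steps thought possible: catalyst intermediate C -> free catalyst + target; reagent + free catalyst -> catalyst intermediate A; starting material + catalyst intermediate A -> catalyst intermediate B; starting material + target -> side product; catalyst intermediate B <-> released group + catalyst intermediate C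
- no earlier run changes the charge of free catalyst; that part of a forecast is a guess

Solve two extreme flasks first. If the catalyst uses the starting material long before target can react with it, target is the whole charge. If the catalyst is slow against that reaction, starting material catches each target as it appears, and side product takes the charge. The real flask lies between, and two times place it.

The first is the use-up time, c(starting material) over the early rate. The early rate reads 0.0347 M min⁻¹ in cedar and 0.0296 M min⁻¹ in oak. Summer shares its starting material with cedar and its reagent with oak, so I take the mean, 0.0321 M min⁻¹, which gives 24.9 min.

The second is the half-life of target against starting material at 0.80 M. Late in oak, target gains 0.0125 M min⁻¹, so about 0.0171 M min⁻¹ of the early rate goes missing, with mean c(target) 0.342 M and c(starting material) near 1.16 M. That reads as 20.0 min.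

Now replace the curves by their means. Over the use-up time, starting material falls and target rises along straight lines, so their product averages the squared charge divided by 6, and each side product counts twice. The loss number, for summer 28.7 %, is the share of the charge ending in side product: the use-up time, times the logarithm of two, over 3 half-lives. The straight target line ignores target already lost, which pushes the number up, so it stays an estimate and is no bound.

No earlier run changes the catalyst, so I guess that the rate follows it. My target is then 71.3 % in summer, 90.4 % in noon and 96.8 % in autumn.

The forecast names target in each flask, with 96 % (89 % to 99 %) in autumn, 73 % (62 % to 84 %) in summer and 90 % (80 % to 96 %) in noon, "rate is proportional to catalyst, side product scales about inversely". My summer figure is lower than the forecast's.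

    catalyst intermediate C → free catalyst + target (k = 0.340 s⁻¹)
    reagent + free catalyst → catalyst intermediate A (k = 5.50 L mol⁻¹ s⁻¹)
    starting material + catalyst intermediate A → catalyst intermediate B (k = 2.50 L mol⁻¹ s⁻¹)
    starting material + target → side product (k = 7.80 × 10⁻⁴ L mol⁻¹ s⁻¹)
    catalyst intermediate B ⇌ released group + catalyst intermediate C (K = 1.00 M, k = 0.310 s⁻¹)

Target reaches 96.4 % in autumn, 75.4 % in summer and 89.7 % in noon, ahead of side product each time. In autumn the use-up time, twice 1.30 min, is 2.60 min, shorter than target's half-life of 0.31 h in summer at the same charge, so the loss number is 3.23 % against 3.57 % found. Raising autumn's starting material to 1.34 M at fixed rate adds 5.7 percentage points by square scaling, and target moves 6 points. The forecast's choice of target would fail with autumn's reagent at 0.40 M, where reagent, the limiting reagent, ends at 0 % and side product holds 62.6 % against target 18.7 %.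

(The earlier runs and the new flask stem from a simulated flask with constants of no real substance, and the scatter is random.)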